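## Retrosynthetic overview

1. The C15 ketone comes from DDQ oxidation of an allylic C15 carbinol (epimer mixture allowed); C5=C6 from a Z-selective Wittig reaction on a lactol; C13=C14 from cross-metathesis of a C12 vinyl group with oct-1-en-3-ol at the lactone stage.
2. The lactone (ring B) comes from reduction of the C9 ketone and ring closure; C8–C7 and C12–C13 come from one-pot vinyl conjugate addition/enolate alkylation on (R)-4-silyloxycyclopent-2-enone.
3. Key step: both ring C–O bonds (C9–O and C11–O) come from one O2 molecule, by [4+2] addition of singlet oxygen to cyclopentadiene and catalytic enantioselective Kornblum–DeLaMare opening of the meso peroxide. This fixes C11, which then controls C12, C8 and C9.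
4. Ring order: the carbocycle (ring A) is bought as cyclopentadiene; the peroxide bridge (ring C) is formed and opened in step 1; lactone ring B is formed in step 3, reduced in step 5 and opened in step 6.

Assumption: cyclopentadiene, cracked from commercial dicyclopentadiene just before use, is treated as a commercial starting material and the cracking is not counted as a step.

## Route

**Step 1**
Reactants: 1 cyclopentadiene
Product: 4 (R)-4-[(tert-butyldimethylsilyl)oxy]cyclopent-2-en-1-one, via meso-endoperoxide 2 (not isolated), via (R)-4-hydroxycyclopent-2-en-1-one 3 (not isolated)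
Conditions: O2 (1 atm), tetraphenylporphyrin (0.05 mol %), white LEDs, CH2Cl2, −78 °C; then squaramide Q1 (5 mol %; the squaramide built from 9-amino-9-deoxy-epi-quinidine or 9-amino-9-deoxy-epi-quinine and 3,5-bis(trifluoromethyl)aniline), −45 °C, 12 h; then TBSCl, imidazole, −45 °C → rt; 4 recrystallised from pentane at −30 °C to raise the ee. The pseudo-enantiomer used as Q1 is chosen so that (R)-3 is formed.
Reagents that add atoms: dioxygen O=O; tert-butyldimethylsilyl chloride CC(C)(C)[Si](C)(C)Cl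
Why: Proposed new method: singlet oxygen adds to the diene in a [4+2] cycloaddition so that both ring C–O bonds (later C9–O and C11–O) come from one O2, and the bifunctional catalyst then performs an enantioselective Kornblum–DeLaMare fragmentation of the strained meso peroxide below its decomposition temperature, the squaramide N–H bonds hydrogen-bonding to one peroxide oxygen while the quinuclidine nitrogen removes only the bridgehead proton on the S-configured carbon in an E2-like step with O–O cleavage, which leaves the R carbinol centre (later C11) untouched; the closest known reaction type is the cinchona-amine-catalysed desymmetrising Kornblum–DeLaMare rearrangement of meso endoperoxides from six- to eight-membered cyclic dienes, not shown for the thermally labile [2.2.1] peroxide of cyclopentadiene, and in situ silylation then traps the water-soluble hydroxy enone as its stable ether.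

**Step 2**
Reactants: 4 (R)-4-[(tert-butyldimethylsilyl)oxy]cyclopent-2-en-1-one; 5 vinylmagnesium bromide; 6 ethyl iodoacetate
Product: 9 ethyl 2-[(1R,2R,3R)-3-[(tert-butyldimethylsilyl)oxy]-5-oxo-2-vinylcyclopentyl]acetate, via bromomagnesium enolate 7 (not isolated), via triphenyltin enolate 8 (not isolated)
Conditions: CH2=CHMgBr (1.3 equiv), CuBr·SMe2 (10 mol %), THF, −78 °C; then Ph3SnCl (1.3 equiv), HMPA, −78 °C; then ICH2CO2Et (3 equiv), −30 °C
Reagents that add atoms: none
Why: Tandem conjugate addition–enolate alkylation (three-component coupling on a 4-silyloxycyclopentenone), in which the vinylcopper species adds anti to the C4 silyloxy group, transmetalation to the non-equilibrating tin enolate suppresses β-elimination of the silyloxy group, and the reactive α-iodo ester alkylates anti to the new vinyl group, giving the trans,trans pattern of C8, C12 and C11.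

**Step 3**
Reactants: 9 ethyl 2-[(1R,2R,3R)-3-[(tert-butyldimethylsilyl)oxy]-5-oxo-2-vinylcyclopentyl]acetate
Product: 11 (3aR,4R,5R,6aS)-5-[(tert-butyldimethylsilyl)oxy]-4-vinylhexahydro-2H-cyclopenta[b]furan-2-one, via cis-hydroxy ester 10 (not isolated)
Conditions: LiBH(s-Bu)3 (L-Selectride, 1.2 equiv), THF, −78 °C → rt; aq. NH4Cl; PPTS (cat.), CH2Cl2, rt if ring closure is incomplete
Reagents that add atoms: none
Why: Diastereoselective ketone reduction by a bulky trialkylborohydride followed by lactonisation, the hydride attacking the cyclopentanone face anti to the adjacent C8 side chain so that the new C9–O bond is cis to the acetate arm and closes to the cis-fused γ-lactone (ring B).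

**Step 4**
Reactants: 11 (3aR,4R,5R,6aS)-5-[(tert-butyldimethylsilyl)oxy]-4-vinylhexahydro-2H-cyclopenta[b]furan-2-one; 12 racemic oct-1-en-3-ol
Product: 13 (3aR,4R,5R,6aS)-5-[(tert-butyldimethylsilyl)oxy]-4-[(1E,3RS)-3-hydroxyoct-1-en-1-yl]hexahydro-2H-cyclopenta[b]furan-2-one (1:1 mixture of carbinol epimers)
Conditions: 12 (3 equiv), second-generation Hoveyda–Grubbs catalyst RuCl2(H2IMes)(=CH-C6H4-2-O-i-Pr) (5 mol %), 1,4-benzoquinone (10 mol %), CH2Cl2, 40 °C
Reagents that add atoms: none
Why: Olefin cross-metathesis, in which the hindered α-branched vinyl group does not homodimerise, excess allylic alcohol drives the exchange to the thermodynamically preferred E alkene, and no other alkene is present to compete; the carbinol is deliberately an epimer mixture because it is oxidised in step 7.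

**Step 5**
Reactants: 13 (3aR,4R,5R,6aS)-5-[(tert-butyldimethylsilyl)oxy]-4-[(1E,3RS)-3-hydroxyoct-1-en-1-yl]hexahydro-2H-cyclopenta[b]furan-2-one
Product: 14 (3aR,4R,5R,6aS)-5-[(tert-butyldimethylsilyl)oxy]-4-[(1E,3RS)-3-hydroxyoct-1-en-1-yl]hexahydro-2H-cyclopenta[b]furan-2-ol (anomer mixture)
Conditions: i-Bu2AlH (2.5 equiv), CH2Cl2, −78 °C; aq. KNaC4H4O6
Reagents that add atoms: none
Why: Partial reduction of a γ-lactone to the lactol by i-Bu2AlH at low temperature, the tetrahedral aluminium acetal being stable until work-up while the silyl ether and alkene are inert.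

**Step 6**
Reactants: 14 (3aR,4R,5R,6aS)-5-[(tert-butyldimethylsilyl)oxy]-4-[(1E,3RS)-3-hydroxyoct-1-en-1-yl]hexahydro-2H-cyclopenta[b]furan-2-ol; 15 (4-carboxybutyl)triphenylphosphonium bromide
Product: 18 (5Z)-7-[(1R,2R,3R,5S)-3,5-dihydroxy-2-[(1E,3RS)-3-hydroxyoct-1-en-1-yl]cyclopentyl]hept-5-enoic acid (PGF2α and its 15-epimer, 1:1), via phosphonium ylide 16 (not isolated), via 11-O-silyl acid 17 (not isolated)
Conditions: 15 (4 equiv), KOt-Bu (8 equiv), THF, 0 °C → rt; then aq. HCl to pH 1, THF, rt, 16 h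
Reagents that add atoms: none
Why: Z-selective Wittig olefination of the lactol (reacting through its open hydroxy aldehyde form) with the non-stabilised carboxylate ylide under lithium-free potassium conditions sets the 5Z alkene, and the acidification needed to extract the acid also hydrolyses the secondary silyl ether.

**Step 7**
Reactants: 18 (5Z)-7-[(1R,2R,3R,5S)-3,5-dihydroxy-2-[(1E,3RS)-3-hydroxyoct-1-en-1-yl]cyclopentyl]hept-5-enoic acid
Product: 19 15-keto-PGF2α, (5Z)-7-[(1R,2R,3R,5S)-3,5-dihydroxy-2-[(E)-3-oxooct-1-en-1-yl]cyclopentyl]hept-5-enoic acid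
Conditions: DDQ (1.5 equiv), 1,4-dioxane, rt
Reagents that add atoms: none
Why: Chemoselective DDQ dehydrogenation of the allylic alcohol (hydride abstraction from the allylic carbinol C–H), which leaves the two non-allylic ring carbinols and the Z alkene untouched and converts both C15 epimers into the same E-enone.

## Compound list

1 | cyclopentadiene | C1=CC=CC1 | starting material
2 | (1R,4S)-2,3-dioxabicyclo[2.2.1]hept-5-ene (meso endoperoxide) | C1=C[C@H]2OO[C@@H]1C2 | intermediate
3 | (R)-4-hydroxycyclopent-2-en-1-one | O=C1C=C[C@H](O)C1 | intermediate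
4 | (R)-4-[(tert-butyldimethylsilyl)oxy]cyclopent-2-en-1-one | O=C1C=C[C@H](O[Si](C)(C)C(C)(C)C)C1 | intermediate
5 | vinylmagnesium bromide | C=C[Mg]Br | starting material
6 | ethyl iodoacetate | CCOC(=O)CI | starting material
7 | bromomagnesium (3R,4R)-4-[(tert-butyldimethylsilyl)oxy]-3-vinylcyclopent-1-en-1-olate | C=C[C@@H]1C=C(O[Mg]Br)C[C@H]1O[Si](C)(C)C(C)(C)C | intermediate
8 | tert-butyl(dimethyl){[(1R,2R)-4-[(triphenylstannyl)oxy]-2-vinylcyclopent-3-en-1-yl]oxy}silane (tin enolate) | C=C[C@@H]1C=C(O[Sn](c2ccccc2)(c2ccccc2)c2ccccc2)C[C@H]1O[Si](C)(C)C(C)(C)C | intermediate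
9 | ethyl 2-[(1R,2R,3R)-3-[(tert-butyldimethylsilyl)oxy]-5-oxo-2-vinylcyclopentyl]acetate | C=C[C@@H]1[C@@H](CC(=O)OCC)C(=O)C[C@H]1O[Si](C)(C)C(C)(C)C | intermediate
10 | ethyl 2-[(1R,2R,3R,5S)-3-[(tert-butyldimethylsilyl)oxy]-5-hydroxy-2-vinylcyclopentyl]acetate | C=C[C@@H]1[C@@H](CC(=O)OCC)[C@@H](O)C[C@H]1O[Si](C)(C)C(C)(C)C | intermediate
11 | (3aR,4R,5R,6aS)-5-[(tert-butyldimethylsilyl)oxy]-4-vinylhexahydro-2H-cyclopenta[b]furan-2-one | C=C[C@@H]1[C@H]2CC(=O)O[C@H]2C[C@H]1O[Si](C)(C)C(C)(C)C | intermediate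
12 | racemic oct-1-en-3-ol | CCCCCC(O)C=C | starting material
13 | (3aR,4R,5R,6aS)-5-[(tert-butyldimethylsilyl)oxy]-4-[(1E,3RS)-3-hydroxyoct-1-en-1-yl]hexahydro-2H-cyclopenta[b]furan-2-one | CCCCCC(O)/C=C/[C@@H]1[C@H]2CC(=O)O[C@H]2C[C@H]1O[Si](C)(C)C(C)(C)C | intermediate
14 | (3aR,4R,5R,6aS)-5-[(tert-butyldimethylsilyl)oxy]-4-[(1E,3RS)-3-hydroxyoct-1-en-1-yl]hexahydro-2H-cyclopenta[b]furan-2-ol (anomer mixture) | CCCCCC(O)/C=C/[C@@H]1[C@H]2CC(O)O[C@H]2C[C@H]1O[Si](C)(C)C(C)(C)C | intermediate
15 | (4-carboxybutyl)triphenylphosphonium bromide | OC(=O)CCCC[P+](c1ccccc1)(c1ccccc1)c1ccccc1.[Br-] | starting material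
16 | potassium 5-(triphenyl-λ5-phosphanylidene)pentanoate (ylide) | [K+].[O-]C(=O)CCCC=P(c1ccccc1)(c1ccccc1)c1ccccc1 | intermediate
17 | (5Z)-7-[(1R,2R,3R,5S)-3-[(tert-butyldimethylsilyl)oxy]-5-hydroxy-2-[(1E,3RS)-3-hydroxyoct-1-en-1-yl]cyclopentyl]hept-5-enoic acid | CCCCCC(O)/C=C/[C@@H]1[C@@H](C/C=C\CCCC(=O)O)[C@@H](O)C[C@H]1O[Si](C)(C)C(C)(C)C | intermediate
18 | (5Z)-7-[(1R,2R,3R,5S)-3,5-dihydroxy-2-[(1E,3RS)-3-hydroxyoct-1-en-1-yl]cyclopentyl]hept-5-enoic acid | CCCCCC(O)/C=C/[C@@H]1[C@@H](C/C=C\CCCC(=O)O)[C@@H](O)C[C@H]1O | intermediate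
19 | 15-keto-PGF2α, (5Z)-7-[(1R,2R,3R,5S)-3,5-dihydroxy-2-[(E)-3-oxooct-1-en-1-yl]cyclopentyl]hept-5-enoic acid | CCCCCC(=O)/C=C/[C@@H]1[C@@H](C/C=C\CCCC(=O)O)[C@@H](O)C[C@H]1O | target

## Step count and risk

Total step count: 7. Longest linear sequence: 7 (1 → 19).

The three steps most likely to fail:

**Step 1 (proposed new method).** The labile peroxide may decompose faster than the catalyst opens it, or the ee may be low. The fallback uses known chemistry, sets out from 1 and comes back at 4. Cyclopentadiene is photooxygenated in the presence of thiourea (O2, rose bengal, light, MeOH, −30 °C → rt) to give cis-cyclopent-4-ene-1,3-diol F1. Lipase-catalysed desymmetrising mono-acetylation (pancreatin, vinyl acetate, Et3N, THF) gives (1S,4R)-4-hydroxycyclopent-2-en-1-yl acetate F2. Silylation (TBSCl, imidazole, DMF) gives (1S,4R)-4-[(tert-butyldimethylsilyl)oxy]cyclopent-2-en-1-yl acetate F3. Methanolysis (K2CO3, MeOH) gives (1S,4R)-4-[(tert-butyldimethylsilyl)oxy]cyclopent-2-en-1-ol F4, and allylic oxidation (MnO2, CH2Cl2) gives 4. Here the enzyme differentiates the two carbinol carbons by acyl transfer, instead of the catalyst differentiating the two bridgehead protons.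

**Step 2.** The enolate may equilibrate and eliminate the silyloxy group, or alkylate poorly. The fallback sets out from 4 and comes back at 9. Copper-catalysed vinyl addition with silyl trapping (CH2=CHMgBr, CuBr·SMe2 10 mol %, TMSCl, THF, −78 °C, Et3N quench) gives the isolable tert-butyl(dimethyl){[(1R,2R)-4-(trimethylsilyloxy)-2-vinylcyclopent-3-en-1-yl]oxy}silane F5. Visible-light photoredox alkylation of this silyl enol ether with ethyl bromoacetate (Ir(ppy)3 1 mol %, blue LEDs, MeCN, rt) then forms the C8–C7 bond by radical addition anti to the vinyl group and gives 9, with no basic enolate present.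

**Step 7.** The oxidation may be slow or unselective on the free triol acid, and the polar product may be hard to purify. The fallback sets out from 11 and comes back at 19, carrying C15 at the ketone oxidation state in masked form so that no late oxidation is needed.
- Cross-metathesis of 11 with oct-1-en-3-one (same ruthenium catalyst, CH2Cl2, 40 °C) gives (3aR,4R,5R,6aS)-5-[(tert-butyldimethylsilyl)oxy]-4-[(E)-3-oxooct-1-en-1-yl]hexahydro-2H-cyclopenta[b]furan-2-one F6.
- Ketalisation (1,2-bis(trimethylsilyloxy)ethane, TMSOTf cat., CH2Cl2, −78 °C) gives (3aR,4R,5R,6aS)-5-[(tert-butyldimethylsilyl)oxy]-4-[(E)-2-(2-pentyl-1,3-dioxolan-2-yl)ethenyl]hexahydro-2H-cyclopenta[b]furan-2-one F7.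
- i-Bu2AlH (CH2Cl2, −78 °C) gives (3aR,4R,5R,6aS)-5-[(tert-butyldimethylsilyl)oxy]-4-[(E)-2-(2-pentyl-1,3-dioxolan-2-yl)ethenyl]hexahydro-2H-cyclopenta[b]furan-2-ol F8.
- Wittig reaction with ylide 16 (from 15 and KOt-Bu, THF) gives (5Z)-7-[(1R,2R,3R,5S)-3-[(tert-butyldimethylsilyl)oxy]-5-hydroxy-2-[(E)-2-(2-pentyl-1,3-dioxolan-2-yl)ethenyl]cyclopentyl]hept-5-enoic acid F9, which is not isolated; the aqueous HCl/THF work-up removes both the silyl ether and the dioxolane to give 19.

## Further compounds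

F1 | step 1 | cis-cyclopent-4-ene-1,3-diol (meso) | O[C@@H]1C=C[C@H](O)C1
F2 | step 1 | (1S,4R)-4-hydroxycyclopent-2-en-1-yl acetate | CC(=O)O[C@@H]1C=C[C@H](O)C1
F3 | step 1 | (1S,4R)-4-[(tert-butyldimethylsilyl)oxy]cyclopent-2-en-1-yl acetate | CC(=O)O[C@@H]1C=C[C@H](O[Si](C)(C)C(C)(C)C)C1
F4 | step 1 | (1S,4R)-4-[(tert-butyldimethylsilyl)oxy]cyclopent-2-en-1-ol | O[C@@H]1C=C[C@H](O[Si](C)(C)C(C)(C)C)C1
F5 | step 2 | tert-butyl(dimethyl){[(1R,2R)-4-(trimethylsilyloxy)-2-vinylcyclopent-3-en-1-yl]oxy}silane | C=C[C@@H]1C=C(O[Si](C)(C)C)C[C@H]1O[Si](C)(C)C(C)(C)C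
F6 | step 7 | (3aR,4R,5R,6aS)-5-[(tert-butyldimethylsilyl)oxy]-4-[(E)-3-oxooct-1-en-1-yl]hexahydro-2H-cyclopenta[b]furan-2-one | CCCCCC(=O)/C=C/[C@@H]1[C@H]2CC(=O)O[C@H]2C[C@H]1O[Si](C)(C)C(C)(C)C
F7 | step 7 | (3aR,4R,5R,6aS)-5-[(tert-butyldimethylsilyl)oxy]-4-[(E)-2-(2-pentyl-1,3-dioxolan-2-yl)ethenyl]hexahydro-2H-cyclopenta[b]furan-2-one | CCCCCC3(OCCO3)/C=C/[C@@H]1[C@H]2CC(=O)O[C@H]2C[C@H]1O[Si](C)(C)C(C)(C)C
F8 | step 7 | (3aR,4R,5R,6aS)-5-[(tert-butyldimethylsilyl)oxy]-4-[(E)-2-(2-pentyl-1,3-dioxolan-2-yl)ethenyl]hexahydro-2H-cyclopenta[b]furan-2-ol | CCCCCC3(OCCO3)/C=C/[C@@H]1[C@H]2CC(O)O[C@H]2C[C@H]1O[Si](C)(C)C(C)(C)C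
F9 | step 7 | (5Z)-7-[(1R,2R,3R,5S)-3-[(tert-butyldimethylsilyl)oxy]-5-hydroxy-2-[(E)-2-(2-pentyl-1,3-dioxolan-2-yl)ethenyl]cyclopentyl]hept-5-enoic acid | CCCCCC3(OCCO3)/C=C/[C@@H]1[C@@H](C/C=C\CCCC(=O)O)[C@@H](O)C[C@H]1O[Si](C)(C)C(C)(C)C
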